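## Retrosynthetic overview
1. The target comes from its guaiacyl O-acetate / syringyl O-TBS derivative; both phenols are unmasked in one pot at the end.
2. Key disconnection: both rings and the OCH2 carbon are removed together (bonds C4–C3a, C4–O5 and O2–C3). This leads back to an acyclic syn-aldol N-acyloxazolidinone plus formaldehyde (Prins bicyclisation; the auxiliary leaves in the same flask).
3. Ring order within that operation: the styrene attacks the O=CH2(+) ion in a 5-exo mode to close the tetrahydrofuran (ring A). The imide C=O then captures the benzylic cation to close the γ-lactone (ring B).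
4. The aldol imide comes from an Evans syn-aldol of an (E)-styrylacetyl oxazolidinone with vanillin acetate. This sets C6 and C6a, which then dictate C3a and C3.
5. The styrylacetic acid comes from a Wittig reaction of O-TBS-syringaldehyde with (2-carboxyethyl)triphenylphosphonium bromide.

Assumption: the SMILES is read as the (3S,3aR,6S,6aS) isomer, cis-fused with both aryl groups exo. Locants follow furo[3,4-c]furan-1-one: C1 lactone C=O, O2, C3 CH-syringyl, C3a, C4 OCH2, O5, C6 CH-guaiacyl, C6a.

## Route

Step 1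
Reactants: 1 syringaldehyde (4-hydroxy-3,5-dimethoxybenzaldehyde)
Product: 2 4-(tert-butyldimethylsilyloxy)-3,5-dimethoxybenzaldehyde
Conditions: TBSCl, imidazole, DMF, rt
Reagents that add atoms: tert-butyldimethylsilyl chloride, CC(C)(C)[Si](C)(C)Cl
Why: Imidazole-promoted silyl ether formation masks the acidic phenol against the ylide base and the later boron enolisation, and no stereocentre is involved.

Step 2
Reactants: 2 4-(tert-butyldimethylsilyloxy)-3,5-dimethoxybenzaldehyde; 3 (2-carboxyethyl)triphenylphosphonium bromide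
Product: 5 (E)-4-[4-(tert-butyldimethylsilyloxy)-3,5-dimethoxyphenyl]but-3-enoic acid, via ylide 4 (not isolated)
Conditions: 3, NaN(SiMe3)2 (2 equiv per 3), THF, −78 → 0 °C; then 2, −78 °C → rt; 1 M HCl work-up
Reagents that add atoms: none
Why: In this Wittig olefination the carboxylate-bearing ylide gives mainly the E β,γ-unsaturated acid with aromatic aldehydes (about 10:1 expected, E acid crystallised), the aryl silyl ether is inert to the amide base, and the E geometry is later translated into the C3 configuration.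

Step 3
Reactants: 5 (E)-4-[4-(tert-butyldimethylsilyloxy)-3,5-dimethoxyphenyl]but-3-enoic acid; 6 (S)-4-benzyloxazolidin-2-one
Product: 8 (S)-4-benzyl-3-{(E)-4-[4-(tert-butyldimethylsilyloxy)-3,5-dimethoxyphenyl]but-3-enoyl}oxazolidin-2-one, via mixed anhydride 7 (not isolated)
Conditions: PivCl, Et3N, THF, −20 °C; then 6, LiCl, −20 °C → rt
Reagents that add atoms: none
Why: Mixed-anhydride N-acylation of the Evans oxazolidinone under LiCl/Et3N needs no strong base, so the styryl double bond and the silyl ether are untouched, and the only stereocentre is bought with 6.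

Step 4
Reactants: 8 (S)-4-benzyl-3-{(E)-4-[4-(tert-butyldimethylsilyloxy)-3,5-dimethoxyphenyl]but-3-enoyl}oxazolidin-2-one; 9 vanillin acetate (4-formyl-2-methoxyphenyl acetate)
Product: 12 (S)-4-benzyl-3-{(2S,3E)-2-[(S)-(4-acetoxy-3-methoxyphenyl)(hydroxy)methyl]-4-[4-(tert-butyldimethylsilyloxy)-3,5-dimethoxyphenyl]but-3-enoyl}oxazolidin-2-one, via boron dienolate 10 (not isolated), via boron aldolate 11 (not isolated)
Conditions: Bu2BOTf, Et3N, CH2Cl2, −78 → 0 °C; then 9, −78 → 0 °C; pH 7 buffer/MeOH work-up (no H2O2)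
Reagents that add atoms: none
Why: In this Evans syn-aldol reaction the Z boron dienolate reacts at its α-carbon through a closed Zimmerman–Traxler chair on the face away from the benzyl group, which sets C6a (S) and C6 (S) (dr > 20:1 expected), while the peroxide-free work-up spares the aryl acetate.

Step 5
Reactants: 12 (S)-4-benzyl-3-{(2S,3E)-2-[(S)-(4-acetoxy-3-methoxyphenyl)(hydroxy)methyl]-4-[4-(tert-butyldimethylsilyloxy)-3,5-dimethoxyphenyl]but-3-enoyl}oxazolidin-2-one
Product: 15 (3S,3aR,6S,6aS)-6-(4-acetoxy-3-methoxyphenyl)-3-[4-(tert-butyldimethylsilyloxy)-3,5-dimethoxyphenyl]tetrahydro-1H,3H-furo[3,4-c]furan-1-one, via oxocarbenium ion 13 (not isolated), via imidium ion 14 (not isolated)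
Conditions: (CH2O)n (2 equiv, pre-dissolved in CF3CO2H, 10 equiv), then 12, CH2Cl2 (0.02 M), −20 → 0 °C
Reagents that add atoms: formaldehyde (used as paraformaldehyde), C=O
Why: Proposed new method: this is a Prins bicyclisation in which the acid condenses the C6 alcohol with formaldehyde to oxocarbenium ion 13, the E-styrene attacks it through its β-carbon in a 5-exo mode (ring A, Markovnikov, positive charge at benzylic C3), the imide carbonyl oxygen held on the opposite alkene face by C6a closes ring B to imidium ion 14, and the water released in the first condensation hydrolyses 14 to lactone 15 and free auxiliary; only the cis-fused bicycle can close, so C6a fixes C3a, anti addition across the E-alkene places the C3 aryl exo, and C6 keeps its aldol configuration because its C–O bond is never broken, the acetate making that benzylic site hard to ionise and the competing 2-oxonia-Cope shift less favourable; the closest known reaction types are 5-exo Prins cyclisations of homoallylic alcohols with cation-stabilising alkene termini, Prins cascades ended by a tethered oxygen nucleophile, 5-endo halolactonisation of styrylacetic acids, and halolactonisation of unsaturated N-acyloxazolidinones with loss of the auxiliary.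

Step 6
Reactants: 15 (3S,3aR,6S,6aS)-6-(4-acetoxy-3-methoxyphenyl)-3-[4-(tert-butyldimethylsilyloxy)-3,5-dimethoxyphenyl]tetrahydro-1H,3H-furo[3,4-c]furan-1-one
Product: 17 (3S,3aR,6S,6aS)-3-(4-hydroxy-3,5-dimethoxyphenyl)-6-(4-hydroxy-3-methoxyphenyl)tetrahydro-1H,3H-furo[3,4-c]furan-1-one (target), via monophenol 16 (not isolated)
Conditions: pyrrolidine (3 equiv), THF, 0 °C; then AcOH (8 equiv), Bu4NF (1.5 equiv), 0 °C
Reagents that add atoms: none
Why: Chemoselective aminolysis removes the aryl acetate (far more electrophilic than the γ-lactone) while the syringyl oxygen is still silylated, so no p-quinone methide can open the lactone, and the acetic-acid-buffered fluoride desilylation that follows keeps the medium non-basic, so no stereocentre is touched.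

## Compound list
1 | syringaldehyde | COc1cc(C=O)cc(OC)c1O | starting material
2 | 4-(tert-butyldimethylsilyloxy)-3,5-dimethoxybenzaldehyde | COc1cc(C=O)cc(OC)c1O[Si](C)(C)C(C)(C)C | intermediate
3 | (2-carboxyethyl)triphenylphosphonium bromide | OC(=O)CC[P+](c1ccccc1)(c1ccccc1)c1ccccc1.[Br-] | starting material
4 | sodium 3-(triphenylphosphoranylidene)propanoate (ylide) | [Na+].[O-]C(=O)CC=P(c1ccccc1)(c1ccccc1)c1ccccc1 | intermediate
5 | (E)-4-[4-(tert-butyldimethylsilyloxy)-3,5-dimethoxyphenyl]but-3-enoic acid | COc1cc(/C=C/CC(=O)O)cc(OC)c1O[Si](C)(C)C(C)(C)C | intermediate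
6 | (S)-4-benzyloxazolidin-2-one | O=C1N[C@@H](Cc2ccccc2)CO1 | starting material
7 | mixed pivalic anhydride of 5 | COc1cc(/C=C/CC(=O)OC(=O)C(C)(C)C)cc(OC)c1O[Si](C)(C)C(C)(C)C | intermediate
8 | (S)-4-benzyl-3-{(E)-4-[4-(TBSO)-3,5-dimethoxyphenyl]but-3-enoyl}oxazolidin-2-one | COc1cc(/C=C/CC(=O)N2C(=O)OC[C@@H]2Cc2ccccc2)cc(OC)c1O[Si](C)(C)C(C)(C)C | intermediate
9 | vanillin acetate (4-formyl-2-methoxyphenyl acetate) | COc1cc(C=O)ccc1OC(C)=O | starting material
10 | Z dibutylboron dienolate of 8 | CCCCB(CCCC)O/C(=C\C=C\c1cc(OC)c(O[Si](C)(C)C(C)(C)C)c(OC)c1)N1C(=O)OC[C@@H]1Cc1ccccc1 | intermediate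
11 | dibutylboron aldolate (O-BBu2 derivative of 12) | O=C(N1C(=O)OC[C@@H]1Cc1ccccc1)[C@@H](/C=C/c1cc(OC)c(O[Si](C)(C)C(C)(C)C)c(OC)c1)[C@H](OB(CCCC)CCCC)c1ccc(OC(C)=O)c(OC)c1 | intermediate
12 | syn-aldol imide, (2S,3E), carbinol (S), auxiliary (S) | O=C(N1C(=O)OC[C@@H]1Cc1ccccc1)[C@@H](/C=C/c1cc(OC)c(O[Si](C)(C)C(C)(C)C)c(OC)c1)[C@H](O)c1ccc(OC(C)=O)c(OC)c1 | intermediate
13 | O-methylidene oxocarbenium ion of 12 | O=C(N1C(=O)OC[C@@H]1Cc1ccccc1)[C@@H](/C=C/c1cc(OC)c(O[Si](C)(C)C(C)(C)C)c(OC)c1)[C@H]([O+]=C)c1ccc(OC(C)=O)c(OC)c1 | intermediate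
14 | bicyclic imidium ion (C1 = N(+) of the oxazolidinone) | COc1cc([C@H]2OC[C@H]3[C@@H]2C(=[N+]2C(=O)OC[C@@H]2Cc2ccccc2)O[C@@H]3c2cc(OC)c(O[Si](C)(C)C(C)(C)C)c(OC)c2)ccc1OC(C)=O | intermediate
15 | (3S,3aR,6S,6aS)-6-(4-acetoxy-3-methoxyphenyl)-3-[4-(TBSO)-3,5-dimethoxyphenyl]tetrahydro-1H,3H-furo[3,4-c]furan-1-one | COc1cc([C@H]2OC[C@H]3[C@@H]2C(=O)O[C@@H]3c2cc(OC)c(O[Si](C)(C)C(C)(C)C)c(OC)c2)ccc1OC(C)=O | intermediate
16 | (3S,3aR,6S,6aS)-6-(4-hydroxy-3-methoxyphenyl)-3-[4-(TBSO)-3,5-dimethoxyphenyl]tetrahydro-1H,3H-furo[3,4-c]furan-1-one | COc1cc([C@H]2OC[C@H]3[C@@H]2C(=O)O[C@@H]3c2cc(OC)c(O[Si](C)(C)C(C)(C)C)c(OC)c2)ccc1O | intermediate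
17 | (3S,3aR,6S,6aS)-3-(4-hydroxy-3,5-dimethoxyphenyl)-6-(4-hydroxy-3-methoxyphenyl)tetrahydro-1H,3H-furo[3,4-c]furan-1-one | COc1cc([C@H]2OC[C@H]3[C@@H]2C(=O)O[C@@H]3c2cc(OC)c(O)c(OC)c2)ccc1O | target

## Step count and risks
Total steps: 6. Longest linear sequence: 6 (1 → 2 → 5 → 8 → 12 → 15 → 17).

**Step 5, the Prins bicyclisation, is the most likely to fail.**
- Failure modes:
  - a 2-oxonia-Cope shift of 13 to the aryl-stabilised oxocarbenium ion;
  - protonation of the styrene by the acid;
  - closure of ring A in the 3,4-trans mode, which cannot lactonise;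
  - hydroxymethylation of the syringyl ring by surplus formaldehyde.
- Fallback, from 12 back to 15:
  - The C1 unit is first installed under basic conditions (MOMCl, iPr2NEt, CH2Cl2) to give the C6 O-methoxymethyl ether F1.
  - Only this acetal is then ionised, under aprotic conditions (SnCl4, 2,6-di-tert-butylpyridine, CH2Cl2, −78 °C). This is an acetal-initiated Prins cyclisation with exactly one C1 unit per molecule and no free Brønsted acid.
  - It passes through 13 and 14, and aqueous NaHCO3 hydrolyses 14, so the route is rejoined at 15. The cost is one extra step.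

**Step 6, the one-pot unmasking, is second.**
- Failure modes:
  - the amine may open the lactone;
  - once the syringyl phenol is free, the p-hydroxybenzyl lactone can ionise to a quinone methide and epimerise or add nucleophiles.
- Fallback, from 15 to 17:
  - Amine chemistry is dropped and the order is reversed.
  - Buffered fluoride (Bu4NF/AcOH, THF, 0 °C) first gives the isolated syringyl phenol guaiacyl acetate F2.
  - The acetate is then removed by a biocatalytic transesterification at neutral pH (immobilised Candida antarctica lipase B, n-BuOH, MTBE, 35 °C). This gives 17.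

**Step 2, the Wittig reaction, is third.**
- Failure modes:
  - ylide 4 can lose triphenylphosphine by β-elimination to acrylate;
  - the E:Z ratio may be poor.
- Fallback, from 2 back to 5:
  - The double bond is made by metathesis instead.
  - Compound 2 is methylenated (MePPh3Br, KOtBu, THF) to 4-(tert-butyldimethylsilyloxy)-3,5-dimethoxystyrene F3.
  - Olefin cross-metathesis with but-3-enoic acid (second-generation Hoveyda–Grubbs catalyst, CH2Cl2, 40 °C) gives the thermodynamic E acid, so the route is rejoined at 5.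

## Further compounds
F1 | step 5 | C6 O-methoxymethyl ether of 12 | O=C(N1C(=O)OC[C@@H]1Cc1ccccc1)[C@@H](/C=C/c1cc(OC)c(O[Si](C)(C)C(C)(C)C)c(OC)c1)[C@H](OCOC)c1ccc(OC(C)=O)c(OC)c1
F2 | step 6 | (3S,3aR,6S,6aS)-6-(4-acetoxy-3-methoxyphenyl)-3-(4-hydroxy-3,5-dimethoxyphenyl)tetrahydro-1H,3H-furo[3,4-c]furan-1-one | COc1cc([C@H]2OC[C@H]3[C@@H]2C(=O)O[C@@H]3c2cc(OC)c(O)c(OC)c2)ccc1OC(C)=O
F3 | step 2 | 4-(tert-butyldimethylsilyloxy)-3,5-dimethoxystyrene | C=Cc1cc(OC)c(O[Si](C)(C)C(C)(C)C)c(OC)c1
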